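**Strategy.** Ring C carries three adjacent CH–O carbons, C2, C3 and C4. The route treats C2 with its oxygen as the carbonyl of the ring-B aldehyde and C3=C4 as an enediol diether, and joins them by a photochemical carbonyl–alkene (2+2) cycloaddition. In one operation this forms C2–C3 and O–C4, closes an oxetane and sets all three stereocentres. The precursors are 3,4,5-triacetoxybenzaldehyde and the twofold-symmetric trans-2,3-diphenyl-2,3-dihydro-1,4-dioxine. Because the oxetane is an acetal at C4, acid later breaks only C4–O, ring A enters there, and the freed C2 hydroxyl is displaced with inversion to close ring C.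

Key step: step 5

**Remarks on the chemistry** (flavan numbering; ring A is the pentaoxygenated benzene, ring B the trihydroxyphenyl ring, ring C the pyran; the target is (2R,3S,4R), that is 2,3-trans-3,4-trans).

- Configuration of the auxiliary: the enantiomer is chosen to deliver the (1R,6R,8S) oxetane 9. On the half-chair with both phenyl groups pseudo-equatorial, axial O–C bond formation anti to the nearer phenyl gives the C3/C4 configuration of the target from only one enantiomer of the dioxine. Only in that series is the dioxane formed after aryl transfer all-equatorial. The mismatched auxiliary would have to react through the boat-like, non-anomeric mode.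
- Ring A is symmetric about its C4a–C7 axis (O5 and O8a, and the two methoxy groups, are interchangeable). A diphenol with one free carbon is therefore used without differentiating its hydroxyls; whichever closes ring C, the other becomes 5-OH.
- Route to the dioxine: the six-membered ring is closed as a lactone, since acid-catalysed acetal exchange on the free 1,2-diol would close a five-membered dioxolane instead.

**Route**

Step 1
Reactants: 1 3,4,5-trihydroxybenzaldehyde
Product: 2 3,4,5-triacetoxybenzaldehyde
Conditions: Ac2O, pyridine, 0 °C → rt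
Reagents that add atoms: acetic anhydride, CC(=O)OC(C)=O
Why: Exhaustive O-acetylation of the phenols (nucleophilic acyl substitution), which keeps the lowest triplet of the aldehyde n,π* in character and later makes the benzylic C2 position electron-poor.

Step 2
Reactants: 3 threo-hydrobenzoin (the enantiomer that leads to 9); 4 ethyl bromoacetate
Product: 6 trans-5,6-diphenyl-1,4-dioxan-2-one, via hydroxy ester 5 (not isolated)
Conditions: NaH (1.1 equiv), THF, 0 °C; 4, 0 °C → rt; then p-TsOH (cat.), toluene, 80 °C
Reagents that add atoms: none
Why: Williamson etherification of the mono-alkoxide followed by lactonisation of the second hydroxyl onto the ester closes a six-membered ring with both phenyl groups equatorial and touches neither stereocentre.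

Step 3
Reactants: 6 trans-5,6-diphenyl-1,4-dioxan-2-one
Product: 7 trans-5,6-diphenyl-1,4-dioxan-2-ol (both C2 epimers)
Conditions: iBu2AlH (1.1 equiv), CH2Cl2, −78 °C; aq. KNaC4H4O6 (tartrate) work-up
Reagents that add atoms: none
Why: Partial hydride reduction of a lactone to the lactol, which should stop at this stage because the aluminium hemiacetal is stable at low temperature.

Step 4
Reactants: 7 trans-5,6-diphenyl-1,4-dioxan-2-ol
Product: 8 trans-2,3-diphenyl-2,3-dihydro-1,4-dioxine
Conditions: MsCl, Et3N, CH2Cl2, 0 °C; then DBU, 40 °C
Reagents that add atoms: none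
Why: Lactol dehydration through the anomeric sulfonate or chloride and base-induced 1,2-elimination, as in the preparation of glycals and 2-oxygenated glycals, can only remove a C3 hydrogen and keeps the acid-sensitive enediol diether in a basic medium.

Step 5
Reactants: 2 3,4,5-triacetoxybenzaldehyde; 8 trans-2,3-diphenyl-2,3-dihydro-1,4-dioxine (the enantiomer that gives the drawn oxetane configuration)
Product: 9 5-[(1R,6R,8S)-trans-3,4-diphenyl-2,5,7-trioxabicyclo[4.2.0]octan-8-yl]benzene-1,2,3-triyl triacetate (cis-fused, aryl endo)
Conditions: hν (350 nm lamps, Pyrex), 8 (2 equiv), degassed benzene, 10 °C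
Reagents that add atoms: none
Why: Proposed new method: excitation of the n,π* band of 2 and intersystem crossing give the triplet aldehyde, whose electrophilic oxygen adds to one of the two symmetry-equivalent alkene carbons of the electron-rich enediol diether 8 to give a triplet 1,4-biradical (an α-oxy ring radical and a benzylic α-oxy radical) that collapses by C–C coupling after spin inversion. The closest known reaction type is the Paternò–Büchi reaction of aromatic aldehydes with 1,3-dioxoles, 2,3-dihydrofuran and the parent 2,3-dihydro-1,4-dioxine, and what has no precedent is absolute control by a twofold-symmetric dihydrodioxine. The one new ring, the oxetane, closes stepwise, O–C4 first and C2–C3 second by radical recombination, and can only be cis-fused to the six-membered ring. C4 is set in the first bond formation, which should be axial on the half-chair with both phenyl groups pseudo-equatorial (chair-like, anti to the nearer phenyl, assisted by the lone pair of the ring oxygen), C3 follows from the cis fusion, and C2 is set at ring closure, where the biradical geometry favoured for spin inversion turns the aryl group to the concave (endo) face as is usual for aromatic aldehydes and cyclic enol ethers. The step needs two selectivities: the choice between the two diastereomeric modes of O–C bonding (the alkene faces are equivalent by symmetry, so the question is which carbon receives oxygen on a given face) and endo over exo; the enantiomer of 8 is chosen so that the axial, anomerically stabilised mode gives the C3 and C4 configuration needed for the target, and the two possible endo adducts are diastereomers that can be separated. Competing hydrogen abstraction and pinacol coupling should be held back by the excess of the very electron-rich alkene.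

Step 6
Reactants: 10 2,6-dimethoxyphenol
Product: 11 2-(benzyloxy)-1,3-dimethoxybenzene
Conditions: BnBr, K2CO3, DMF, 60 °C
Reagents that add atoms: benzyl bromide, BrCc1ccccc1
Why: Williamson ether synthesis on the phenoxide protects the oxygen that becomes O7 as a hydrogenolysable ether.

Step 7
Reactants: 11 2-(benzyloxy)-1,3-dimethoxybenzene
Product: 12 3-(benzyloxy)-1,5-dibromo-2,4-dimethoxybenzene
Conditions: NBS (2.1 equiv), MeCN, 0 °C → rt, dark
Reagents that add atoms: N-bromosuccinimide, O=C1CCC(=O)N1Br
Why: Electrophilic aromatic bromination enters twice at the positions ortho to one methoxy group and para to the other, the remaining position being activated only by the twisted central benzyloxy group.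

Step 8
Reactants: 12 3-(benzyloxy)-1,5-dibromo-2,4-dimethoxybenzene
Product: 14 5-(benzyloxy)-4,6-dimethoxybenzene-1,3-diol, via bis(pinacol boronate) 13 (not isolated)
Conditions: B2pin2, Pd(dppf)Cl2, KOAc, 1,4-dioxane, 90 °C; then aq. H2O2, THF, NaHCO3 buffer, 0 °C
Reagents that add atoms: hydrogen peroxide, OO (both phenolic oxygens); bis(pinacolato)diboron, CC1(C)OB(OC1(C)C)B1OC(C)(C)C(C)(C)O1 (boron of 13 only)
Why: Double Miyaura borylation followed by oxidative C–B to C–O conversion (aryl migration from boron to peroxide oxygen) turns both C–Br bonds into phenols under conditions that leave the benzyl ether intact.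

Step 9
Reactants: 9 oxetane acetal; 14 5-(benzyloxy)-4,6-dimethoxybenzene-1,3-diol
Product: 15 5-{(S)-[(2R,3R)-3-(4-benzyloxy-2,6-dihydroxy-3,5-dimethoxyphenyl)-trans-5,6-diphenyl-1,4-dioxan-2-yl](hydroxy)methyl}benzene-1,2,3-triyl triacetate
Conditions: BF3·OEt2 (0.3 equiv), 14 (1.5 equiv), 4 Å molecular sieves, CH2Cl2, −78 → 0 °C
Reagents that add atoms: none
Why: Friedel–Crafts alkylation of a phenol by an acetal-derived oxocarbenium ion (the aryl C-glycosylation manifold, possibly through the O-aryl acetal and its O-to-C shift): BF3 cleaves the strained acetal C4–O bond and not the benzylic C2–O bond, whose ionisation the triacetoxyphenyl group disfavours, the only free carbon of 14 attacks C4, and reversible ionisation of the resulting ortho-hydroxybenzylic ether should let ring A settle equatorial and trans to the C3 side chain, which with the matched enantiomer of the auxiliary is the all-equatorial dioxane and sets C4 as in the target.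

Step 10
Reactants: 15 diphenol–benzylic alcohol
Product: 16 (2R,3S,4R)-7-benzyloxy-5-hydroxy-6,8-dimethoxy-2-(3,4,5-triacetoxyphenyl)flavan whose O3 and O4 are joined by a threo-1,2-diphenylethane-1,2-diyl bridge (2,3-diphenyl-1,4-dioxane trans-fused on C3–C4)
Conditions: PPh3, DIAD, THF (0.01 M), 0 °C → rt
Reagents that add atoms: none
Why: Intramolecular Mitsunobu etherification, in which either of the two equivalent ring-A phenols displaces the activated secondary benzylic C2–O in an SN2 step, inverts C2 to give the 2,3-trans flavan and closes ring C as a trans-fused six-membered ring, the electron-poor aryl group suppressing ionisation at C2.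

Step 11
Reactants: 16 bridged flavan triacetate
Product: 17 (2R,3S,4R)-7-benzyloxy-5-hydroxy-6,8-dimethoxy-2-(3,4,5-trihydroxyphenyl)flavan with the same O3,O4 diphenylethanediyl bridge
Conditions: K2CO3 (0.2 equiv), degassed MeOH/THF, 0 °C; AcOH quench
Reagents that add atoms: none
Why: Base-catalysed transesterification of the three aryl acetates with methanol at low temperature and under exclusion of air should leave the benzyl ether, the dioxane bridge and all stereocentres untouched.

Step 12
Reactants: 17 bridged flavan
Product: 18 (2R,3S,4R)-6,8-dimethoxy-2-(3,4,5-trihydroxyphenyl)-3,4-dihydro-2H-chromene-3,4,5,7-tetrol (target, CNP0305400.1)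
Conditions: H2 (4 bar), Pd(OH)2 on carbon, THF/MeOH, rt
Reagents that add atoms: none
Why: Heterogeneous hydrogenolysis of benzylic C–O bonds should cleave the O7 benzyl ether and both O–CH(Ph) bonds of the bridge under neutral conditions, under which the hindered, electron-rich C4–O and C2–O1 bonds of the flavan should react more slowly, and no stereocentre is involved.

**Compound list**

1 | 3,4,5-trihydroxybenzaldehyde | O=Cc1cc(O)c(O)c(O)c1 | starting material
2 | 3,4,5-triacetoxybenzaldehyde | CC(=O)Oc1cc(C=O)cc(OC(C)=O)c1OC(C)=O | intermediate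
3 | threo-hydrobenzoin, threo-1,2-diphenylethane-1,2-diol (one enantiomer; configuration of the auxiliary not encoded in this or the later SMILES) | OC(c1ccccc1)C(O)c1ccccc1 | starting material
4 | ethyl bromoacetate | CCOC(=O)CBr | starting material
5 | ethyl 2-(threo-2-hydroxy-1,2-diphenylethoxy)acetate | CCOC(=O)COC(c1ccccc1)C(O)c1ccccc1 | intermediate (not isolated)
6 | trans-5,6-diphenyl-1,4-dioxan-2-one | O=C1COC(c2ccccc2)C(c2ccccc2)O1 | intermediate
7 | trans-5,6-diphenyl-1,4-dioxan-2-ol (both C2 epimers) | OC1COC(c2ccccc2)C(c2ccccc2)O1 | intermediate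
8 | trans-2,3-diphenyl-2,3-dihydro-1,4-dioxine | C1=COC(c2ccccc2)C(c2ccccc2)O1 | intermediate
9 | 5-[(1R,6R,8S)-trans-3,4-diphenyl-2,5,7-trioxabicyclo[4.2.0]octan-8-yl]benzene-1,2,3-triyl triacetate | CC(=O)Oc1cc(cc(OC(C)=O)c1OC(C)=O)[C@@H]1O[C@@H]2OC(c3ccccc3)C(c3ccccc3)O[C@H]12 | intermediate
10 | 2,6-dimethoxyphenol | COc1cccc(OC)c1O | starting material
11 | 2-(benzyloxy)-1,3-dimethoxybenzene | COc1cccc(OC)c1OCc1ccccc1 | intermediate
12 | 3-(benzyloxy)-1,5-dibromo-2,4-dimethoxybenzene | COc1c(Br)cc(Br)c(OC)c1OCc1ccccc1 | intermediate
13 | 2,2'-[5-(benzyloxy)-4,6-dimethoxy-1,3-phenylene]bis(4,4,5,5-tetramethyl-1,3,2-dioxaborolane) | COc1c(B2OC(C)(C)C(C)(C)O2)cc(B2OC(C)(C)C(C)(C)O2)c(OC)c1OCc1ccccc1 | intermediate (not isolated)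
14 | 5-(benzyloxy)-4,6-dimethoxybenzene-1,3-diol | COc1c(O)cc(O)c(OC)c1OCc1ccccc1 | intermediate
15 | 5-{(S)-[(2R,3R)-3-(4-benzyloxy-2,6-dihydroxy-3,5-dimethoxyphenyl)-trans-5,6-diphenyl-1,4-dioxan-2-yl](hydroxy)methyl}benzene-1,2,3-triyl triacetate | CC(=O)Oc1cc(cc(OC(C)=O)c1OC(C)=O)[C@H](O)[C@H]1OC(c2ccccc2)C(c2ccccc2)O[C@@H]1c1c(O)c(OC)c(OCc2ccccc2)c(OC)c1O | intermediate
16 | (2R,3S,4R)-7-benzyloxy-5-hydroxy-6,8-dimethoxy-2-(3,4,5-triacetoxyphenyl)flavan, O3 and O4 bridged by threo-1,2-diphenylethane-1,2-diyl | COc1c(OCc3ccccc3)c(OC)c2c(c1O)[C@H]1OC(c3ccccc3)C(c3ccccc3)O[C@@H]1[C@@H](c1cc(OC(C)=O)c(OC(C)=O)c(OC(C)=O)c1)O2 | intermediate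
17 | (2R,3S,4R)-7-benzyloxy-5-hydroxy-6,8-dimethoxy-2-(3,4,5-trihydroxyphenyl)flavan, O3 and O4 bridged by threo-1,2-diphenylethane-1,2-diyl | COc1c(OCc3ccccc3)c(OC)c2c(c1O)[C@H]1OC(c3ccccc3)C(c3ccccc3)O[C@@H]1[C@@H](c1cc(O)c(O)c(O)c1)O2 | intermediate
18 | (2R,3S,4R)-6,8-dimethoxy-2-(3,4,5-trihydroxyphenyl)-3,4-dihydro-2H-chromene-3,4,5,7-tetrol | COc1c(O)c(OC)c2c(c1O)[C@@H](O)[C@H](O)[C@@H](c1cc(O)c(O)c(O)c1)O2 | target

**Step count.** 12 steps in total. The longest linear sequence is 8 steps (steps 2, 3, 4, 5, 9, 10, 11, 12 from threo-hydrobenzoin); the aldehyde (1 step) and ring A (3 steps) are made separately.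

**Steps most likely to fail**

1. Step 5 (Proposed new method). The first O–C bond may form with too little discrimination between the two diastereomeric modes, the aryl group may turn exo at ring closure, or hydrogen abstraction from the benzylic ether positions may compete. Fallback by known chemistry, setting out from 14 and 1 and coming back at 18, replaces the oxetane chemistry by the classical dihydroflavonol route. Diphenol 14 is C-acetylated at its one free carbon (Houben–Hoesch reaction with MeCN, ZnCl2 and HCl, then hydrolysis) to give 1-[4-(benzyloxy)-2,6-dihydroxy-3,5-dimethoxyphenyl]ethan-1-one F1, which is protected (MOMCl, iPr2NEt) as its bis(methoxymethyl) ether F2. Aldehyde 1 is benzylated (BnBr, K2CO3) to 3,4,5-tris(benzyloxy)benzaldehyde F3, and Claisen–Schmidt condensation of F2 with F3 (KOH, EtOH) gives the (E)-chalcone F4. Juliá–Colonna epoxidation (poly-leucine of the handedness that delivers the αR,βS epoxide, urea–hydrogen peroxide, DBU) gives the epoxy ketone F5. HCl in MeOH removes the MOM groups, and a liberated phenol opens the epoxide at the benzylic carbon to give the (2R,3R)-dihydroflavonol F6. NaBH4 reduces the C4 ketone to the 2,3-trans-3,4-trans diol F7, and hydrogenolysis of the four benzyl ethers (H2, Pd/C) gives 18.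

2. Step 9. The Lewis acid may ionise the benzylic C2–O bond in place of the acetal C4–O bond, the oxocarbenium ion may lose a proton to an enol ether, or ring A may be delivered cis to the C3 side chain without equilibrating.

3. Step 12. Hydrogenolytic loss of the benzylic C4 oxygen (or opening of ring C at C2–O1) may compete with the slow cleavage of the hindered secondary benzylic ethers of the bridge. The fallback sets out from 17 and comes back at 18, using dissolving-metal cleavage in place of catalytic hydrogenolysis: excess Li in liquid NH3/THF at −78 °C, then NH4Cl. Electrons are accepted by the unsubstituted phenyl rings only, because rings A and B are present as phenoxides that resist reduction. The bridge leaves by reductive β-elimination as stilbene, which is reduced further to 1,2-diphenylethane, and the O7 benzyl group leaves as toluene; no new compound is formed on the way.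

**Further compounds**

F1 | step 5 | 1-[4-(benzyloxy)-2,6-dihydroxy-3,5-dimethoxyphenyl]ethan-1-one | CC(=O)c1c(O)c(OC)c(OCc2ccccc2)c(OC)c1O
F2 | step 5 | 1-[4-(benzyloxy)-3,5-dimethoxy-2,6-bis(methoxymethoxy)phenyl]ethan-1-one | CC(=O)c1c(OCOC)c(OC)c(OCc2ccccc2)c(OC)c1OCOC
F3 | step 5 | 3,4,5-tris(benzyloxy)benzaldehyde | O=Cc1cc(OCc2ccccc2)c(OCc2ccccc2)c(OCc2ccccc2)c1
F4 | step 5 | (E)-1-[4-(benzyloxy)-3,5-dimethoxy-2,6-bis(methoxymethoxy)phenyl]-3-[3,4,5-tris(benzyloxy)phenyl]prop-2-en-1-one | O=C(/C=C/c1cc(OCc2ccccc2)c(OCc2ccccc2)c(OCc2ccccc2)c1)c1c(OCOC)c(OC)c(OCc2ccccc2)c(OC)c1OCOC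
F5 | step 5 | [4-(benzyloxy)-3,5-dimethoxy-2,6-bis(methoxymethoxy)phenyl]{(2R,3S)-3-[3,4,5-tris(benzyloxy)phenyl]oxiran-2-yl}methanone | O=C(c1c(OCOC)c(OC)c(OCc2ccccc2)c(OC)c1OCOC)[C@@H]1O[C@H]1c1cc(OCc2ccccc2)c(OCc2ccccc2)c(OCc2ccccc2)c1
F6 | step 5 | (2R,3R)-7-(benzyloxy)-3,5-dihydroxy-6,8-dimethoxy-2-[3,4,5-tris(benzyloxy)phenyl]-2,3-dihydro-4H-chromen-4-one | COc1c(OCc3ccccc3)c(OC)c2c(c1O)C(=O)[C@H](O)[C@@H](c1cc(OCc3ccccc3)c(OCc3ccccc3)c(OCc3ccccc3)c1)O2
F7 | step 5 | (2R,3S,4R)-7-(benzyloxy)-6,8-dimethoxy-2-[3,4,5-tris(benzyloxy)phenyl]-3,4-dihydro-2H-chromene-3,4,5-triol | COc1c(OCc3ccccc3)c(OC)c2c(c1O)[C@@H](O)[C@H](O)[C@@H](c1cc(OCc3ccccc3)c(OCc3ccccc3)c(OCc3ccccc3)c1)O2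
F0 | step 12 | none | none
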